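**Strategy.** With C1 the lactone carbonyl, C3 and C4 the ring-fusion carbons and C6 the chain-bearing carbon, the lactone oxygen on C4 and the tetrahydrofuran oxygen on C6 are 1,3-related on two methylated quaternary carbons, and C3 is beta to C1. Both ring C–O bonds (O–C3 and O–C1) are therefore disconnected to a (3S,5S)-3,5-dimethyl-1,2-dioxolane that carries a methyl (E)-acrylate on C4 and the phenyldienyl chain on C6. Reductive cleavage of its O–O bond releases a ditertiary diol that closes the tetrahydrofuran ring by oxa-Michael addition and the lactone ring by acyl substitution in the same operation, creating C3. The dioxolane core comes from radical oxygenation of a vinylcyclopropane and is resolved enzymatically.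

Key step: step 14

Numbering used below: C1 lactone carbonyl, C2 its CH2, C3 ring-fusion CH, C4 ring-fusion C(CH3), C5 ring CH2, C6 the C(CH3) that bears the chain, C7–C18 the chain. TBS = tert-butyldimethylsilyl; DMP = Dess–Martin periodinane.

Assumption: the lipase in step 9 acylates the (3R,5R) alcohol faster, so the wanted (3S,5S) alcohol 14 is the one recovered. The sense and the absolute configuration must be established on the first run (crystalline heavy-atom ester, or correlation of 24 with the natural product); the fallback for step 9 does not depend on them.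

**Step 1**
Reactants: 1 but-2-yn-1-ol
Product: 3 (2Z)-3-iodo-2-methylbut-2-en-1-ol, via cyclic alkenylmagnesium alkoxide 2 (not isolated)
Conditions: MeMgBr (3 equiv), CuI (10 mol%), THF, −10 °C→rt; then I2, −78→0 °C
Reagents that add atoms: methylmagnesium bromide, C[Mg]Br; iodine, [I][I]
Why: Copper-catalysed anti-carbomagnesiation of the propargylic alkoxide places the new methyl on the carbon next to CH2O through a five-membered magnesium chelate, and iodinolysis of the C–Mg bond with retention gives the Z iodide (the geometry is defined but not needed later, because step 7 erases it).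

**Step 2**
Reactants: 4 9-bromononan-1-ol
Product: 5 [(9-bromononyl)oxy](tert-butyl)dimethylsilane
Conditions: TBSCl, imidazole, CH2Cl2, 0 °C→rt
Reagents that add atoms: tert-butyldimethylsilyl chloride, CC(C)(C)[Si](C)(C)Cl
Why: Standard silylation of a primary alcohol; the TBS ether should withstand the organozinc, carbenoid, ylide, radical, ozone and hydride steps and is removed with fluoride in step 11.

**Step 3**
Reactants: 5 [(9-bromononyl)oxy](tert-butyl)dimethylsilane; 3 (2Z)-3-iodo-2-methylbut-2-en-1-ol
Product: 7 (2Z)-12-(TBSO)-2,3-dimethyldodec-2-en-1-ol, via alkylzinc bromide 6 (not isolated)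
Conditions: 5, Zn dust, LiCl, THF, 50 °C; then 3, PdCl2(dppf) (5 mol%), THF, 50 °C
Reagents that add atoms: none
Why: Negishi alkyl–alkenyl cross-coupling: LiCl-assisted zinc insertion into the primary bromide gives 6, which (used in excess, since the free hydroxyl may bind one equivalent as zinc alkoxide) couples with the iodide with retention of alkene geometry, the wide-bite-angle ligand favouring reductive elimination over β-hydride loss.

**Step 4**
Reactants: 7 (2Z)-12-(TBSO)-2,3-dimethyldodec-2-en-1-ol
Product: 8 racemic {2-[9-(TBSO)nonyl]-1,2-dimethylcyclopropyl}methanol (CH2OH cis to the chain)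
Conditions: Et2Zn, CH2I2, CH2Cl2, 0 °C→rt
Reagents that add atoms: diiodomethane, C(I)I
Why: Hydroxyl-directed Simmons–Smith cyclopropanation (Furukawa reagent) of an electron-rich tetrasubstituted allylic alcohol, stereospecifically syn; the product is racemic, which is immaterial because both ring stereocentres are erased in step 7.

**Step 5**
Reactants: 8 racemic {2-[9-(TBSO)nonyl]-1,2-dimethylcyclopropyl}methanol
Product: 9 racemic 2-[9-(TBSO)nonyl]-1,2-dimethylcyclopropane-1-carbaldehyde (CHO cis to the chain)
Conditions: DMP, NaHCO3, CH2Cl2, 0 °C→rt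
Reagents that add atoms: none
Why: Dess–Martin oxidation of a primary alcohol to an aldehyde that has no α-hydrogen, under buffered conditions that spare the silyl ether and the cyclopropane.

**Step 6**
Reactants: 9 racemic 2-[9-(TBSO)nonyl]-1,2-dimethylcyclopropane-1-carbaldehyde
Product: 10 racemic tert-butyl{[9-(2-ethenyl-1,2-dimethylcyclopropyl)nonyl]oxy}dimethylsilane (vinyl cis to the chain)
Conditions: Ph3PCH3Br, KOtBu, THF, 0 °C→rt
Reagents that add atoms: methyltriphenylphosphonium bromide, C[P+](c1ccccc1)(c1ccccc1)c1ccccc1.[Br-]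
Why: Wittig methylenation; the small non-stabilised ylide should cope with the neopentyl-type, non-enolisable aldehyde.

**Step 7**
Reactants: 10 racemic tert-butyl{[9-(2-ethenyl-1,2-dimethylcyclopropyl)nonyl]oxy}dimethylsilane
Product: 11 racemic tert-butyl({9-[(3RS,5RS)-5-ethenyl-3,5-dimethyl-1,2-dioxolan-3-yl]nonyl}oxy)dimethylsilane (methyl groups cis)
Conditions: PhSSPh (0.2 equiv), AIBN (0.1 equiv), O2 (1 atm), hν, MeCN, 0 °C
Reagents that add atoms: dioxygen, O=O
Why: Thiyl-radical-catalysed oxygenation of a vinylcyclopropane (Feldman oxygenation): PhS• adds to the vinyl terminus, the cyclopropylcarbinyl radical opens to the tertiary radical at the chain-bearing carbon, O2 is captured, the peroxyl radical closes 5-exo onto the allyl sulfide and β-scission returns PhS• and the vinyl group; both quaternary centres (C4 and C6) are created here without a strong facial bias, so the product is racemic and should be accompanied by its trans-dimethyl diastereomer, which is removed by chromatography here or after step 8.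

**Step 8**
Reactants: 11 racemic tert-butyl({9-[(3RS,5RS)-5-ethenyl-3,5-dimethyl-1,2-dioxolan-3-yl]nonyl}oxy)dimethylsilane
Product: 13 racemic {(3RS,5RS)-5-[9-(TBSO)nonyl]-3,5-dimethyl-1,2-dioxolan-3-yl}methanol, via dioxolanecarbaldehyde 12 (not isolated)
Conditions: O3, CH2Cl2/MeOH, −78 °C; then NaBH4, −78→0 °C; chromatography
Reagents that add atoms: ozone, [O-][O+]=O
Why: Ozonolysis with reductive (borohydride) work-up; the di-tertiary dialkyl peroxide and the silyl ether are inert to ozone and NaBH4, and the free hydroxyl next to the ring should make removal of any remaining trans isomer easy (the cis isomer to be recognised by the NOE between the two methyl groups).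

**Step 9**
Reactants: 13 racemic {(3RS,5RS)-5-[9-(TBSO)nonyl]-3,5-dimethyl-1,2-dioxolan-3-yl}methanol
Product: 14 {(3S,5S)-5-[9-(TBSO)nonyl]-3,5-dimethyl-1,2-dioxolan-3-yl}methanol
Conditions: immobilised Burkholderia cepacia lipase, vinyl acetate, t-BuOMe, 30 °C, stopped just past half conversion; chromatography
Reagents that add atoms: none
Why: Lipase-catalysed kinetic resolution by irreversible transesterification with vinyl acetate; primary carbinols on a quaternary stereocentre are an established if demanding substrate class, and running slightly beyond half conversion raises the enantiomeric purity of the unreacted (3S,5S) alcohol, which fixes C4 and C6 in absolute terms.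

**Step 10**
Reactants: 14 {(3S,5S)-5-[9-(TBSO)nonyl]-3,5-dimethyl-1,2-dioxolan-3-yl}methanol; 15 methyl (triphenylphosphoranylidene)acetate
Product: 17 methyl (2E)-3-{(3S,5S)-5-[9-(TBSO)nonyl]-3,5-dimethyl-1,2-dioxolan-3-yl}prop-2-enoate, via dioxolanecarbaldehyde 16 (not isolated)
Conditions: DMP, NaHCO3, CH2Cl2, 0 °C→rt; then 15 (3 equiv), rt
Reagents that add atoms: none
Why: Tandem Dess–Martin oxidation–Wittig olefination; the aldehyde has no α-hydrogen and is trapped without isolation, and the stabilised ylide gives the E enoate and does not reduce the peroxide.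

**Step 11**
Reactants: 17 methyl (2E)-3-{(3S,5S)-5-[9-(TBSO)nonyl]-3,5-dimethyl-1,2-dioxolan-3-yl}prop-2-enoate
Product: 18 methyl (2E)-3-[(3S,5S)-5-(9-hydroxynonyl)-3,5-dimethyl-1,2-dioxolan-3-yl]prop-2-enoate
Conditions: HF·pyridine, pyridine, THF, 0 °C→rt
Reagents that add atoms: none
Why: Fluoride-mediated desilylation under buffered, non-basic conditions that leave the enoate and the dialkyl peroxide untouched.

**Step 12**
Reactants: 18 methyl (2E)-3-[(3S,5S)-5-(9-hydroxynonyl)-3,5-dimethyl-1,2-dioxolan-3-yl]prop-2-enoate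
Product: 19 methyl (2E)-3-[(3S,5S)-3,5-dimethyl-5-(9-oxononyl)-1,2-dioxolan-3-yl]prop-2-enoate
Conditions: DMP, NaHCO3, CH2Cl2, 0 °C→rt
Reagents that add atoms: none
Why: Dess–Martin oxidation of the primary alcohol under buffered conditions tolerated by the peroxide and the enoate.

**Step 13**
Reactants: 19 methyl (2E)-3-[(3S,5S)-3,5-dimethyl-5-(9-oxononyl)-1,2-dioxolan-3-yl]prop-2-enoate; 20 diethyl cinnamylphosphonate
Product: 21 methyl (2E)-3-{(3S,5S)-3,5-dimethyl-5-[(9E,11E)-12-phenyldodeca-9,11-dien-1-yl]-1,2-dioxolan-3-yl}prop-2-enoate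
Conditions: 20 (1.1 equiv), LiN(SiMe3)2, THF, −78 °C; then 19, −78 °C→rt
Reagents that add atoms: none
Why: Horner–Wadsworth–Emmons olefination with the lithiated allylic phosphonate: the anion should add to the aldehyde far faster than to the hindered enoate, give the new C15=C16 bond E with the cinnamyl geometry retained, and find no hydrogen on the peroxide carbons for a Kornblum–DeLaMare fragmentation.

**Step 14**
Reactants: 21 methyl (2E)-3-{(3S,5S)-3,5-dimethyl-5-[(9E,11E)-12-phenyldodeca-9,11-dien-1-yl]-1,2-dioxolan-3-yl}prop-2-enoate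
Product: 24 plakortone P, via dihydroxy enoate 22 (not isolated), via tetrahydrofuranyl acetate 23 (not isolated)
Conditions: Zn dust, AcOH/Et2O (1:4), 0 °C→rt; filter, evaporate; then DBU (0.3 equiv), PhMe, rt
Reagents that add atoms: none
Why: Zinc transfers two electrons into the weak O–O bond (protons from AcOH) to give the ditertiary diol 22 with both C–O bonds, and hence C4 and C6, intact; the closest known reaction type is reductive cleavage of 1,2-dioxolanes and endoperoxides to 1,3-diols followed by hydroxy-enoate oxa-Michael addition and lactonisation. The tetrahydrofuran ring closes by 5-exo-trig conjugate addition of the C6 hydroxyl to C3, and the lactone ring by 5-exo-trig acyl substitution of the C4 hydroxyl at C1 with loss of methanol. C3 is the only new stereocentre and is set under thermodynamic control: the oxa-Michael addition is reversible under DBU and only adduct 23, with the C2 arm cis to the C4 oxygen, can lactonise, because a trans-fused 2,6-dioxabicyclo[3.3.0]octanone is prohibitively strained, so irreversible lactonisation should drain the equilibrium to the (3S) product. The step needs chemoselectivity for O–O over the enoate and the phenyldiene, which rests on the low strength of the peroxide bond compared with what Zn/AcOH can reduce at room temperature. Fragmentation to ketones cannot compete because neither peroxide carbon carries hydrogen, and the C4 hydroxyl has no alternative closure since addition to C3 or C2 would give a three- or four-membered ring.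

**Compound list** (racemates are written as both enantiomers joined by a dot)

1 | but-2-yn-1-ol | CC#CCO | starting material
2 | 3,4-dimethyl-2,5-dihydro-1,2-oxamagnesole (cyclic alkenylmagnesium alkoxide) | CC1=C(C)[Mg]OC1 | intermediate (not isolated)
3 | (2Z)-3-iodo-2-methylbut-2-en-1-ol | OC/C(C)=C(C)\I | intermediate
4 | 9-bromononan-1-ol | OCCCCCCCCCBr | starting material
5 | [(9-bromononyl)oxy](tert-butyl)dimethylsilane | BrCCCCCCCCCO[Si](C)(C)C(C)(C)C | intermediate
6 | [9-(tert-butyldimethylsilyloxy)nonyl]zinc bromide | Br[Zn]CCCCCCCCCO[Si](C)(C)C(C)(C)C | intermediate (not isolated)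
7 | (2Z)-12-(tert-butyldimethylsilyloxy)-2,3-dimethyldodec-2-en-1-ol | OC/C(C)=C(C)\CCCCCCCCCO[Si](C)(C)C(C)(C)C | intermediate
8 | racemic {2-[9-(tert-butyldimethylsilyloxy)nonyl]-1,2-dimethylcyclopropyl}methanol, CH2OH cis to the chain | OC[C@@]1(C)C[C@@]1(C)CCCCCCCCCO[Si](C)(C)C(C)(C)C.OC[C@]1(C)C[C@]1(C)CCCCCCCCCO[Si](C)(C)C(C)(C)C | intermediate
9 | racemic 2-[9-(tert-butyldimethylsilyloxy)nonyl]-1,2-dimethylcyclopropane-1-carbaldehyde, CHO cis to the chain | O=C[C@@]1(C)C[C@@]1(C)CCCCCCCCCO[Si](C)(C)C(C)(C)C.O=C[C@]1(C)C[C@]1(C)CCCCCCCCCO[Si](C)(C)C(C)(C)C | intermediate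
10 | racemic tert-butyl{[9-(2-ethenyl-1,2-dimethylcyclopropyl)nonyl]oxy}dimethylsilane, vinyl cis to the chain | C=C[C@@]1(C)C[C@@]1(C)CCCCCCCCCO[Si](C)(C)C(C)(C)C.C=C[C@]1(C)C[C@]1(C)CCCCCCCCCO[Si](C)(C)C(C)(C)C | intermediate
11 | racemic tert-butyl({9-[(3RS,5RS)-5-ethenyl-3,5-dimethyl-1,2-dioxolan-3-yl]nonyl}oxy)dimethylsilane, methyl groups cis | C[C@]1(CCCCCCCCCO[Si](C)(C)C(C)(C)C)C[C@@](C)(C=C)OO1.C[C@@]1(CCCCCCCCCO[Si](C)(C)C(C)(C)C)C[C@](C)(C=C)OO1 | intermediate
12 | racemic (3RS,5RS)-5-[9-(tert-butyldimethylsilyloxy)nonyl]-3,5-dimethyl-1,2-dioxolane-3-carbaldehyde | C[C@]1(CCCCCCCCCO[Si](C)(C)C(C)(C)C)C[C@@](C)(C=O)OO1.C[C@@]1(CCCCCCCCCO[Si](C)(C)C(C)(C)C)C[C@](C)(C=O)OO1 | intermediate (not isolated)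
13 | racemic {(3RS,5RS)-5-[9-(tert-butyldimethylsilyloxy)nonyl]-3,5-dimethyl-1,2-dioxolan-3-yl}methanol | C[C@]1(CCCCCCCCCO[Si](C)(C)C(C)(C)C)C[C@@](C)(CO)OO1.C[C@@]1(CCCCCCCCCO[Si](C)(C)C(C)(C)C)C[C@](C)(CO)OO1 | intermediate
14 | {(3S,5S)-5-[9-(tert-butyldimethylsilyloxy)nonyl]-3,5-dimethyl-1,2-dioxolan-3-yl}methanol | C[C@]1(CCCCCCCCCO[Si](C)(C)C(C)(C)C)C[C@@](C)(CO)OO1 | intermediate
15 | methyl (triphenylphosphoranylidene)acetate | COC(=O)C=P(c1ccccc1)(c1ccccc1)c1ccccc1 | starting material
16 | (3S,5S)-5-[9-(tert-butyldimethylsilyloxy)nonyl]-3,5-dimethyl-1,2-dioxolane-3-carbaldehyde | C[C@]1(CCCCCCCCCO[Si](C)(C)C(C)(C)C)C[C@@](C)(C=O)OO1 | intermediate (not isolated)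
17 | methyl (2E)-3-{(3S,5S)-5-[9-(tert-butyldimethylsilyloxy)nonyl]-3,5-dimethyl-1,2-dioxolan-3-yl}prop-2-enoate | C[C@]1(CCCCCCCCCO[Si](C)(C)C(C)(C)C)C[C@@](C)(/C=C/C(=O)OC)OO1 | intermediate
18 | methyl (2E)-3-[(3S,5S)-5-(9-hydroxynonyl)-3,5-dimethyl-1,2-dioxolan-3-yl]prop-2-enoate | C[C@]1(CCCCCCCCCO)C[C@@](C)(/C=C/C(=O)OC)OO1 | intermediate
19 | methyl (2E)-3-[(3S,5S)-3,5-dimethyl-5-(9-oxononyl)-1,2-dioxolan-3-yl]prop-2-enoate | C[C@]1(CCCCCCCCC=O)C[C@@](C)(/C=C/C(=O)OC)OO1 | intermediate
20 | diethyl cinnamylphosphonate | CCOP(=O)(OCC)C/C=C/c1ccccc1 | starting material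
21 | methyl (2E)-3-{(3S,5S)-3,5-dimethyl-5-[(9E,11E)-12-phenyldodeca-9,11-dien-1-yl]-1,2-dioxolan-3-yl}prop-2-enoate, methyl groups cis | C[C@]1(CCCCCCCC/C=C/C=C/c2ccccc2)C[C@@](C)(/C=C/C(=O)OC)OO1 | intermediate (precursor of the key step)
22 | methyl (2E,4S,6S,15E,17E)-4,6-dihydroxy-4,6-dimethyl-18-phenyloctadeca-2,15,17-trienoate | C[C@](O)(CCCCCCCC/C=C/C=C/c1ccccc1)C[C@@](C)(/C=C/C(=O)OC)O | intermediate (not isolated)
23 | methyl 2-{(2S,3S,5S)-3-hydroxy-3,5-dimethyl-5-[(9E,11E)-12-phenyldodeca-9,11-dien-1-yl]oxolan-2-yl}acetate | C[C@]1(CCCCCCCC/C=C/C=C/c2ccccc2)C[C@](C)(O)[C@H](CC(=O)OC)O1 | intermediate (not isolated)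
24 | plakortone P, (1S,5S,7S)-1,7-dimethyl-7-[(9E,11E)-12-phenyldodeca-9,11-dien-1-yl]-2,6-dioxabicyclo[3.3.0]octan-3-one (C3, C4 and C6 all S) | C[C@]1(CCCCCCCC/C=C/C=C/c2ccccc2)C[C@]2(C)OC(=O)C[C@@H]2O1 | target

**Total step count:** 14.
**Longest linear sequence:** 13 steps (from 1 through steps 1 and 3–14; the same count from 4 through steps 2–14).

**Steps most likely to fail**

Step 14. The cascade may stall after O–O cleavage. Conjugate addition of a tertiary hydroxyl to an acyclic E enoate can be slow or revert, and the tertiary allylic hydroxyl may be lost under acid before the rings close. The fallback reverses the order of the two ring closures; it sets out from 14 and comes back at 24. Alcohol 14 is oxidised to aldehyde 16 (DMP) and olefinated under Still–Gennari conditions (methyl bis(2,2,2-trifluoroethyl)phosphonoacetate, KN(SiMe3)2, 18-crown-6, THF, −78 °C) to the silyl-protected (Z)-enoate F1. The operations of steps 11–13 then give in turn the hydroxy (Z)-enoate F2, the aldehyde (Z)-enoate F3 and the (Z)-dioxolanyl acrylate F4. Zn/AcOH cleaves the peroxide to the (Z)-dihydroxy ester F5, in which the ester lies within reach of the C4 hydroxyl, so that lactonisation to the hydroxy butenolide F6 should follow at once. DBU then adds the C6 hydroxyl to C3 of the butenolide, a better acceptor than the open-chain enoate; the tether allows only the cis-fused bicycle, which is 24.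

Step 9. The enzyme may discriminate poorly between the enantiomers, since the stereocentre next to the carbinol is quaternary, or may acylate the wanted antipode. The fallback replaces kinetic resolution by separation of covalent diastereomers; it sets out from 13 and comes back at 14. Acylation of 13 with (1S,4R)-camphanic chloride (Et3N, DMAP, CH2Cl2) gives the (3S,5S) camphanate F7 and the (3R,5R) camphanate F8, which have no epimerisable centre and are separated by chromatography or HPLC. Methanolysis of F7 (K2CO3, MeOH) returns 14.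

Step 7. The radical chain may be diverted: thiol–ene addition without ring opening, opening toward the ring CH2, or hydroperoxide by-products, with low conversion as the result. The fallback builds the same ring by an ionic [3+2] annulation of a peroxycarbenium ion with an alkene; it sets out from 6 and comes back at 11. Negishi coupling of 6 with 2-bromopropene (PdCl2(dppf)) gives the 1,1-disubstituted alkene F9. Ozonolysis in CH2Cl2/MeOH without reductive work-up gives the methoxy hydroperoxide F10, and silylation (Et3SiCl, imidazole) gives the triethylsilyl peroxyketal F11. With SnCl4 and 2-methylbuta-1,3-diene in CH2Cl2 at −78 °C, the peroxycarbenium ion should attack the methylene end of the 1,1-disubstituted alkene of the diene. The resulting tertiary allyl cation is then captured at its tertiary end by the silylperoxy oxygen, giving 11 together with its trans isomer, which is removed as in the main route. Applying this annulation to a diene is an extension of the known alkene scope.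

**Further compounds**

F1 | step 14 | methyl (2Z)-3-{(3S,5S)-5-[9-(tert-butyldimethylsilyloxy)nonyl]-3,5-dimethyl-1,2-dioxolan-3-yl}prop-2-enoate | C[C@]1(CCCCCCCCCO[Si](C)(C)C(C)(C)C)C[C@@](C)(/C=C\C(=O)OC)OO1
F2 | step 14 | methyl (2Z)-3-[(3S,5S)-5-(9-hydroxynonyl)-3,5-dimethyl-1,2-dioxolan-3-yl]prop-2-enoate | C[C@]1(CCCCCCCCCO)C[C@@](C)(/C=C\C(=O)OC)OO1
F3 | step 14 | methyl (2Z)-3-[(3S,5S)-3,5-dimethyl-5-(9-oxononyl)-1,2-dioxolan-3-yl]prop-2-enoate | C[C@]1(CCCCCCCCC=O)C[C@@](C)(/C=C\C(=O)OC)OO1
F4 | step 14 | methyl (2Z)-3-{(3S,5S)-3,5-dimethyl-5-[(9E,11E)-12-phenyldodeca-9,11-dien-1-yl]-1,2-dioxolan-3-yl}prop-2-enoate | C[C@]1(CCCCCCCC/C=C/C=C/c2ccccc2)C[C@@](C)(/C=C\C(=O)OC)OO1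
F5 | step 14 | methyl (2Z,4S,6S,15E,17E)-4,6-dihydroxy-4,6-dimethyl-18-phenyloctadeca-2,15,17-trienoate | C[C@](O)(CCCCCCCC/C=C/C=C/c1ccccc1)C[C@@](C)(/C=C\C(=O)OC)O
F6 | step 14 | (5S)-5-[(2S,11E,13E)-2-hydroxy-2-methyl-14-phenyltetradeca-11,13-dien-1-yl]-5-methylfuran-2(5H)-one | C[C@](O)(CCCCCCCC/C=C/C=C/c1ccccc1)C[C@@]1(C)C=CC(=O)O1
F7 | step 9 | {(3S,5S)-5-[9-(tert-butyldimethylsilyloxy)nonyl]-3,5-dimethyl-1,2-dioxolan-3-yl}methyl (1S,4R)-camphanate | C[C@]1(CCCCCCCCCO[Si](C)(C)C(C)(C)C)C[C@@](C)(COC(=O)[C@@]23CC[C@@](C)(C(=O)O2)C3(C)C)OO1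
F8 | step 9 | {(3R,5R)-5-[9-(tert-butyldimethylsilyloxy)nonyl]-3,5-dimethyl-1,2-dioxolan-3-yl}methyl (1S,4R)-camphanate | C[C@@]1(CCCCCCCCCO[Si](C)(C)C(C)(C)C)C[C@](C)(COC(=O)[C@@]23CC[C@@](C)(C(=O)O2)C3(C)C)OO1
F9 | step 7 | tert-butyldimethyl[(10-methylundec-10-en-1-yl)oxy]silane | C=C(C)CCCCCCCCCO[Si](C)(C)C(C)(C)C
F10 | step 7 | tert-butyl[(10-hydroperoxy-10-methoxyundecyl)oxy]dimethylsilane | CC(OC)(OO)CCCCCCCCCO[Si](C)(C)C(C)(C)C
F11 | step 7 | tert-butyl({10-methoxy-10-[(triethylsilyl)peroxy]undecyl}oxy)dimethylsilane | CC(OC)(OO[Si](CC)(CC)CC)CCCCCCCCCO[Si](C)(C)C(C)(C)C
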